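The plan cuts the central coumarin (unit B) at its C2–C3 bond and at the ether bond from the oxygen on C3(B) to C7 of unit A. C3(B) carries an aryloxy group next to the C2 lactone carbonyl, and C7 of unit A lies para to C4a, so charge placed there can drain through the C3=C4 alkene into the lactone carbonyl of unit A. A Passerini–Smiles coupling of an arylacetaldehyde, umbelliferone and tert-butyl isocyanide exploits both facts and should form both bonds in one operation without closing a ring. The aldehyde already holds the B–C biaryl: a 7-methoxycoumarin bonded at C8 to a phenylacetaldehyde bearing an ortho MOM ether and a methoxy group.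

Key step: step 9

Assumption: the target is taken without a defined configuration of the C8(B)–C8(C) biaryl axis; compounds 13 to 16 are racemic at C3 of unit B and may be rotamer mixtures, all of which converge once that centre becomes sp2 in step 11.

Step 1
Reactants: 1 umbelliferone (7-hydroxy-2H-chromen-2-one)
Product: 2 7-hydroxy-8-iodo-2H-chromen-2-one
Conditions: I2, KI, 20% aq NH3, 0 °C to rt; acidic work-up
Reagents that add atoms: iodine, [I][I]
Why: Electrophilic aromatic iodination of the phenoxide, for which C8 (between the phenoxide carbon and C8a) is the established site of attack on umbelliferone in ammoniacal iodine.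

Step 2
Reactants: 2 7-hydroxy-8-iodo-2H-chromen-2-one
Product: 3 8-iodo-7-methoxy-2H-chromen-2-one
Conditions: MeI, K2CO3, acetone, 56 °C
Reagents that add atoms: iodomethane, CI
Why: Williamson ether synthesis on the acidic 7-hydroxyl, with carbonate in acetone too mild to open the lactone.

Step 3
Reactants: 3 8-iodo-7-methoxy-2H-chromen-2-one; 4 2,6-dimethoxyphenylboronic acid (2 equiv)
Product: 5 8-(2,6-dimethoxyphenyl)-7-methoxy-2H-chromen-2-one
Conditions: Pd(OAc)2 (5 mol%), SPhos (10 mol%), K3PO4, toluene/H2O 10:1, 90 °C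
Reagents that add atoms: none
Why: Suzuki–Miyaura coupling in which the dialkylbiarylphosphine-ligated zerovalent palladium formed in situ is suited to tetra-ortho-substituted biaryls, the excess boronic acid offsetting protodeboronation.

Step 4
Reactants: 5 8-(2,6-dimethoxyphenyl)-7-methoxy-2H-chromen-2-one
Product: 6 2,4-dimethoxy-3-(7-methoxy-2-oxo-2H-chromen-8-yl)benzaldehyde
Conditions: Cl2CHOMe, TiCl4, CH2Cl2, 0 °C; aqueous work-up
Reagents that add atoms: dichloromethyl methyl ether, COC(Cl)Cl; water, O
Why: Rieche formylation should attack the only doubly activated carbon, ortho to one methoxy and para to the other on the dimethoxyphenyl ring, because the Lewis acid-complexed coumarin ring is far less nucleophilic.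

Step 5
Reactants: 6 2,4-dimethoxy-3-(7-methoxy-2-oxo-2H-chromen-8-yl)benzaldehyde
Product: 7 2-hydroxy-4-methoxy-3-(7-methoxy-2-oxo-2H-chromen-8-yl)benzaldehyde
Conditions: BCl3, CH2Cl2, −78 to 0 °C; aqueous work-up
Reagents that add atoms: none
Why: Chelation-controlled ether cleavage, in which boron bound to the formyl oxygen removes only the methyl group of the ortho methoxy through a six-membered chelate and leaves the two remote methoxy groups alone.

Step 6
Reactants: 7 2-hydroxy-4-methoxy-3-(7-methoxy-2-oxo-2H-chromen-8-yl)benzaldehyde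
Product: 8 4-methoxy-2-(methoxymethoxy)-3-(7-methoxy-2-oxo-2H-chromen-8-yl)benzaldehyde
Conditions: MOMCl, K2CO3, DMF, 0 °C to rt
Reagents that add atoms: chloromethyl methyl ether, COCCl
Why: Williamson-type O-alkylation of the phenoxide with a small, highly reactive chloromethyl ether, which should reach the flanked oxygen and distinguishes it from the two methyl ethers for later release.

Step 7
Reactants: 8 4-methoxy-2-(methoxymethoxy)-3-(7-methoxy-2-oxo-2H-chromen-8-yl)benzaldehyde
Product: 9 7-methoxy-8-[6-methoxy-3-(2-methoxyethenyl)-2-(methoxymethoxy)phenyl]-2H-chromen-2-one (E/Z mixture)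
Conditions: Ph3P(CH2OMe)Cl, KN(SiMe3)2, THF, 0 °C; then 8, −78 to 0 °C
Reagents that add atoms: (methoxymethyl)triphenylphosphonium chloride, COC[P+](c1ccccc1)(c1ccccc1)c1ccccc1.[Cl-]
Why: Wittig olefination with the preformed methoxymethylene ylide, which at low temperature should take the aldehyde far faster than the lactone or enoate, the alkene geometry being irrelevant.

Step 8
Reactants: 9 7-methoxy-8-[6-methoxy-3-(2-methoxyethenyl)-2-(methoxymethoxy)phenyl]-2H-chromen-2-one
Product: 11 2-[4-methoxy-2-(methoxymethoxy)-3-(7-methoxy-2-oxo-2H-chromen-8-yl)phenyl]acetaldehyde, via alpha-mercurio aldehyde 10 (not isolated)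
Conditions: Hg(OAc)2, THF/H2O 10:1, 0 °C to rt; then sat aq KI
Reagents that add atoms: water, O
Why: Oxymercuration–demercuration hydrolysis of the enol ether by divalent mercury runs near neutrality, so the aryl MOM ether should survive where aqueous acid could free the phenol and let it cyclise onto the aldehyde to a benzofuran.

Step 9
Reactants: 11 2-[4-methoxy-2-(methoxymethoxy)-3-(7-methoxy-2-oxo-2H-chromen-8-yl)phenyl]acetaldehyde; 1 umbelliferone (1.2 equiv); 12 tert-butyl isocyanide (1.5 equiv)
Product: 14 N-tert-butyl-3-[4-methoxy-2-(methoxymethoxy)-3-(7-methoxy-2-oxo-2H-chromen-8-yl)phenyl]-2-[(2-oxo-2H-chromen-7-yl)oxy]propanamide (racemic), via aryl imidate 13 (not isolated)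
Conditions: MeOH (1 M), 55 °C, sealed tube
Reagents that add atoms: none
Why: Proposed new method: umbelliferone, close in acidity to the nitrophenols, hydrogen-bonds to the aldehyde, the isocyanide carbon adds to the carbonyl carbon to make the C2–C3 bond of unit B, and the phenoxide captures the nitrilium ion as aryl imidate 13; the secondary hydroxyl then attacks C7 of unit A ipso through a five-membered spiro Meisenheimer anion whose charge spreads from C4a over the C3=C4 alkene to the lactone carbonyl, and collapse moves the aryl group to the aldehyde-derived oxygen while the former phenol oxygen becomes the amide carbonyl. The closest known reaction type is the Passerini–Smiles coupling of aldehydes and isocyanides with nitrophenols or electron-poor hydroxy heteroaromatics, which has not been shown with a hydroxycoumarin as the acidic phenol. No ring is closed, because the spiro ring is only transient. The new stereocentre at C3 of unit B forms without control as a racemate, which is acceptable because step 11 converts it into an sp2 carbon. The step needs the Smiles migration to outrun reversal of the imidate and self-condensation of the aldehyde; the para-vinylogous ester activation of C7 and the irreversible amide formation provide the drive, and the MOM ether stops the neighbouring phenol oxygen of 11 from trapping the aldehyde or the nitrilium ion.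

Step 10
Reactants: 14 N-tert-butyl-3-[4-methoxy-2-(methoxymethoxy)-3-(7-methoxy-2-oxo-2H-chromen-8-yl)phenyl]-2-[(2-oxo-2H-chromen-7-yl)oxy]propanamide
Product: 16 7-methoxy-8-(7-methoxy-2-oxo-2H-chromen-8-yl)-3-[(2-oxo-2H-chromen-7-yl)oxy]-3,4-dihydro-2H-chromen-2-one (racemic), via free phenol amide 15 (not isolated)
Conditions: HCl (1.25 M in MeOH), THF, 45 °C; evaporate; TsOH·H2O (2 equiv), toluene, 110 °C
Reagents that add atoms: none
Why: Acid-catalysed acetal methanolysis removes the MOM group with the formaldehyde unit trapped as its dimethyl acetal, and the freed phenol then lactonises by intramolecular acyl substitution on the alpha-aryloxy amide, driven by six-membered ring formation and by protonation of the departing tert-butylamine.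

Step 11
Reactants: 16 7-methoxy-8-(7-methoxy-2-oxo-2H-chromen-8-yl)-3-[(2-oxo-2H-chromen-7-yl)oxy]-3,4-dihydro-2H-chromen-2-one
Product: 17 7-methoxy-8-(7-methoxy-2-oxo-2H-chromen-8-yl)-3-[(2-oxo-2H-chromen-7-yl)oxy]-2H-chromen-2-one
Conditions: DDQ (2.5 equiv), 1,4-dioxane, 100 °C
Reagents that add atoms: none
Why: DDQ dehydrogenation of a dihydrocoumarin, in which hydride is abstracted from C4 (benzylic and para to the C7 methoxy group) and proton loss from C3 gives the aromatic pyranone and erases the stereocentre.

Step 12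
Reactants: 17 7-methoxy-8-(7-methoxy-2-oxo-2H-chromen-8-yl)-3-[(2-oxo-2H-chromen-7-yl)oxy]-2H-chromen-2-one
Product: 18 triumbelletin, 7-hydroxy-8-(7-hydroxy-2-oxo-2H-chromen-8-yl)-3-[(2-oxo-2H-chromen-7-yl)oxy]-2H-chromen-2-one
Conditions: BBr3 (8 equiv), CH2Cl2, −78 °C to rt; aqueous work-up
Reagents that add atoms: none
Why: Lewis acid cleavage of the two aryl methyl ethers by BBr3 breaks only the methyl–oxygen bonds, whereas the three lactones and the aryl–O–C3 ether contain only sp2 carbon–oxygen bonds that bromide cannot displace.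

Compound list
1 | umbelliferone (7-hydroxy-2H-chromen-2-one) | O=c1ccc2ccc(O)cc2o1 | starting material
2 | 7-hydroxy-8-iodo-2H-chromen-2-one | O=c1ccc2ccc(O)c(I)c2o1 | intermediate
3 | 8-iodo-7-methoxy-2H-chromen-2-one | COc1ccc2ccc(=O)oc2c1I | intermediate
4 | 2,6-dimethoxyphenylboronic acid | COc1cccc(OC)c1B(O)O | starting material
5 | 8-(2,6-dimethoxyphenyl)-7-methoxy-2H-chromen-2-one | COc1cccc(OC)c1-c1c(OC)ccc2ccc(=O)oc12 | intermediate
6 | 2,4-dimethoxy-3-(7-methoxy-2-oxo-2H-chromen-8-yl)benzaldehyde | O=Cc1ccc(OC)c(c1OC)-c1c(OC)ccc2ccc(=O)oc12 | intermediate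
7 | 2-hydroxy-4-methoxy-3-(7-methoxy-2-oxo-2H-chromen-8-yl)benzaldehyde | O=Cc1ccc(OC)c(c1O)-c1c(OC)ccc2ccc(=O)oc12 | intermediate
8 | 4-methoxy-2-(methoxymethoxy)-3-(7-methoxy-2-oxo-2H-chromen-8-yl)benzaldehyde | O=Cc1ccc(OC)c(c1OCOC)-c1c(OC)ccc2ccc(=O)oc12 | intermediate
9 | 7-methoxy-8-[6-methoxy-3-(2-methoxyethenyl)-2-(methoxymethoxy)phenyl]-2H-chromen-2-one (E/Z mixture, geometry undefined) | COC=Cc1ccc(OC)c(c1OCOC)-c1c(OC)ccc2ccc(=O)oc12 | intermediate
10 | 2-(acetoxymercurio)-2-[4-methoxy-2-(methoxymethoxy)-3-(7-methoxy-2-oxo-2H-chromen-8-yl)phenyl]acetaldehyde | O=CC([Hg]OC(C)=O)c1ccc(OC)c(c1OCOC)-c1c(OC)ccc2ccc(=O)oc12 | intermediate (not isolated)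
11 | 2-[4-methoxy-2-(methoxymethoxy)-3-(7-methoxy-2-oxo-2H-chromen-8-yl)phenyl]acetaldehyde | O=CCc1ccc(OC)c(c1OCOC)-c1c(OC)ccc2ccc(=O)oc12 | intermediate
12 | tert-butyl isocyanide | CC(C)(C)[N+]#[C-] | starting material
13 | 2-oxo-2H-chromen-7-yl N-tert-butyl-2-hydroxy-3-[4-methoxy-2-(methoxymethoxy)-3-(7-methoxy-2-oxo-2H-chromen-8-yl)phenyl]propanimidate (racemic) | CC(C)(C)N=C(Oc1ccc2ccc(=O)oc2c1)C(O)Cc1ccc(OC)c(c1OCOC)-c1c(OC)ccc2ccc(=O)oc12 | intermediate (not isolated)
14 | N-tert-butyl-3-[4-methoxy-2-(methoxymethoxy)-3-(7-methoxy-2-oxo-2H-chromen-8-yl)phenyl]-2-[(2-oxo-2H-chromen-7-yl)oxy]propanamide (racemic, centre undefined) | CC(C)(C)NC(=O)C(Cc1ccc(OC)c(c1OCOC)-c1c(OC)ccc2ccc(=O)oc12)Oc1ccc2ccc(=O)oc2c1 | intermediate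
15 | N-tert-butyl-3-[2-hydroxy-4-methoxy-3-(7-methoxy-2-oxo-2H-chromen-8-yl)phenyl]-2-[(2-oxo-2H-chromen-7-yl)oxy]propanamide (racemic) | CC(C)(C)NC(=O)C(Cc1ccc(OC)c(c1O)-c1c(OC)ccc2ccc(=O)oc12)Oc1ccc2ccc(=O)oc2c1 | intermediate (not isolated)
16 | 7-methoxy-8-(7-methoxy-2-oxo-2H-chromen-8-yl)-3-[(2-oxo-2H-chromen-7-yl)oxy]-3,4-dihydro-2H-chromen-2-one (racemic) | O=C1Oc2c(-c3c(OC)ccc4ccc(=O)oc34)c(OC)ccc2CC1Oc1ccc2ccc(=O)oc2c1 | intermediate
17 | 7-methoxy-8-(7-methoxy-2-oxo-2H-chromen-8-yl)-3-[(2-oxo-2H-chromen-7-yl)oxy]-2H-chromen-2-one | O=c1oc2c(-c3c(OC)ccc4ccc(=O)oc34)c(OC)ccc2cc1Oc1ccc2ccc(=O)oc2c1 | intermediate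
18 | triumbelletin | O=c1ccc2ccc(Oc3cc4ccc(O)c(-c5c(O)ccc6ccc(=O)oc56)c4oc3=O)cc2o1 | target

Total step count: 12.
Longest linear sequence: 12 steps, from umbelliferone 1 to triumbelletin 18; building blocks 4, 12 and a second portion of 1 enter in steps 3 and 9.

Steps most likely to fail

Step 9. The Smiles migration may be too slow on a ring activated only through a vinylogous ester, so that the imidate reverts and the aldehyde is lost to self-condensation. The fallback uses known chemistry, sets out from 11 and returns at 14. A classical Passerini reaction of 11 with acetic acid and 12 (CH2Cl2, rt) should give 1-(tert-butylamino)-3-[4-methoxy-2-(methoxymethoxy)-3-(7-methoxy-2-oxo-2H-chromen-8-yl)phenyl]-1-oxopropan-2-yl acetate F1. Brief methanolysis (catalytic K2CO3, MeOH, 0 °C) should free the alpha-hydroxy amide, N-tert-butyl-2-hydroxy-3-[4-methoxy-2-(methoxymethoxy)-3-(7-methoxy-2-oxo-2H-chromen-8-yl)phenyl]propanamide F2. A Mitsunobu etherification of F2 with umbelliferone 1 (PPh3, DIAD, THF, 0 °C to rt) should then install the aryl ether and deliver 14.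

Step 10. Expulsion of the bulky tert-butylamine by a phenol flanked by the biaryl may be slow, so that the amide persists under prolonged heating. The fallback sets out from 14 and returns at 16. The MOM group is removed with HCl in MeOH and phenol 15 is isolated. Warm trifluoroacetic acid (70 °C) should then dealkylate the nitrogen by loss of the tert-butyl cation as isobutene, giving the primary amide 3-[2-hydroxy-4-methoxy-3-(7-methoxy-2-oxo-2H-chromen-8-yl)phenyl]-2-[(2-oxo-2H-chromen-7-yl)oxy]propanamide F3. This amide may already close in that medium; if not, TsOH·H2O in toluene at 110 °C should lactonise it with loss of ammonia to 16.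

Step 11. Hydride abstraction at C4 may stall because the C3 aryloxy group destabilises the developing cation inductively, or the quinone may oxidise the electron-rich rings instead. The fallback sets out from 16 and returns at 17. Radical bromination (NBS, catalytic AIBN, PhCF3, 80 °C) should give 4-bromo-7-methoxy-8-(7-methoxy-2-oxo-2H-chromen-8-yl)-3-[(2-oxo-2H-chromen-7-yl)oxy]-3,4-dihydro-2H-chromen-2-one F4. Any bromide formed at C3 instead leads to the same alkene. Dehydrobromination with Et3N in CH2Cl2 at rt should then give 17.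

Further compounds
F1 | step 9 | 1-(tert-butylamino)-3-[4-methoxy-2-(methoxymethoxy)-3-(7-methoxy-2-oxo-2H-chromen-8-yl)phenyl]-1-oxopropan-2-yl acetate (racemic) | CC(=O)OC(Cc1ccc(OC)c(c1OCOC)-c1c(OC)ccc2ccc(=O)oc12)C(=O)NC(C)(C)C
F2 | step 9 | N-tert-butyl-2-hydroxy-3-[4-methoxy-2-(methoxymethoxy)-3-(7-methoxy-2-oxo-2H-chromen-8-yl)phenyl]propanamide (racemic) | OC(Cc1ccc(OC)c(c1OCOC)-c1c(OC)ccc2ccc(=O)oc12)C(=O)NC(C)(C)C
F3 | step 10 | 3-[2-hydroxy-4-methoxy-3-(7-methoxy-2-oxo-2H-chromen-8-yl)phenyl]-2-[(2-oxo-2H-chromen-7-yl)oxy]propanamide (racemic) | NC(=O)C(Cc1ccc(OC)c(c1O)-c1c(OC)ccc2ccc(=O)oc12)Oc1ccc2ccc(=O)oc2c1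
F4 | step 11 | 4-bromo-7-methoxy-8-(7-methoxy-2-oxo-2H-chromen-8-yl)-3-[(2-oxo-2H-chromen-7-yl)oxy]-3,4-dihydro-2H-chromen-2-one (diastereomer mixture) | O=C1Oc2c(-c3c(OC)ccc4ccc(=O)oc34)c(OC)ccc2C(Br)C1Oc1ccc2ccc(=O)oc2c1
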